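Start from a small charge: this flask holds 1.80 equivalents of nucleophile, fewer than the dawn run's 2.50 and the summer run's 3.94.

| setting | dawn | summer | flask |
|---|---|---|---|
| electrophile | 0.18 M | 0.18 M | 0.18 M |
| nucleophile | 0.45 M | 0.71 M | 0.324 M |
| free base | 0.18 M | 0.18 M | 0.180 M |
| remark | run made earlier | run made earlier |  |
| time |  |  | 4.0 h |

| run | time / h | target / % | isomer of the product / % | electrophile / % |
|---|---|---|---|---|
| dawn | 0.417 | 31.1 | 43.6 | 0.6 |
| dawn | 1.33 | 30.4 | 43.2 | 0.3 |
| dawn | 2.00 | 29.8 | 43.4 | 0.4 |
| dawn | 3.00 | 30.2 | 42.6 | 0.4 |
| dawn | 5.00 | 31.3 | 42.6 | 0 |
| summer | 0.417 | 34.1 | 47.3 | 0 |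
| summer | 1.33 | 34.7 | 48.4 | 0 |
| summer | 2.00 | 33.7 | 47.3 | 0 |
| summer | 3.00 | 34.1 | 46.5 | 0 |
| summer | 5.00 | 33.9 | 48.0 | 0 |

(each reading ± 0.5 percentage points)

- a species is counted by the electrophile in it: one self-condensation product counts as two
- the earlier runs were read with a standard deviation of 0.5 percentage points
- steps that have been proposed: nucleophile + acid set free <-> protonated nucleophile; target <-> isomer of the product; electrophile + nucleophile -> acid set free + target; acid set free + free base <-> salt of the base; 2 electrophile -> self-condensation product
- the reaction counts as stopped when no species that holds the electrophile changes by six tenths of a point or more over the second half of the time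

- which holds at 4.0 h: what has brought the reaction to rest, or that it has not come to rest (forward and back rates have come level / the nucleophile has run out first / it is still moving / all of the electrophile has reacted / the free base has run out first)
- how much target there is at 4.0 h, in percent of the electrophile charged
- how much isomer of the product there is at 4.0 h, in percent of the electrophile charged

By 0.417 h the electrophile reads 0.6% at dawn and 0% in summer, so treat it as consumed at 4.0 h, about ten times that reading. Let Y be target plus isomer of the product, averaged over the readings: 73.6% at dawn, 81.6% in summer. Count the remainder M as self-condensation product. Divide Y/M by the equivalents: dawn reads 1.12, summer 1.12. Their mean, w = 1.12, is a selectivity factor: electrophile coupled over electrophile self-condensed, per equivalent of nucleophile.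

For this flask, W = w times equivalents = 2.02, so M is one part in one plus W, 33.1%, and Y is 66.9%. Check the limits: this needs 0.120 M of nucleophile and frees as much acid, less than the 0.324 M of nucleophile and 0.180 M of free base charged. W gives no split, so add the isomer-to-target ratio read from both runs, 1.40: expect 27.8% target and 39.1% isomer of the product.

The forecast says all of the electrophile has reacted, with 27.5% target and 38.5% isomer of the product, “with self-condensation making up the remainder”.

This flask gives 27.7% target and 38.8% isomer of the product at 4.0 h: all of the electrophile has reacted.

    nucleophile + acid set free ⇌ protonated nucleophile, settled at all times (K = 140 M⁻¹)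
    target ⇌ isomer of the product (K = 1.40, k = 0.0200 s⁻¹)
    electrophile + nucleophile → acid set free + target (k = 0.0890 M⁻¹ s⁻¹)
    acid set free + free base ⇌ salt of the base, settled at all times (K = 32000 M⁻¹)
    2 electrophile → self-condensation product (k = 0.0790 M⁻¹ s⁻¹)

Self-condensation product stands at 33.4% in this flask at 4.00 h. Apply w to the neighbour flask with 0.13 M of nucleophile, 0.722 equiv: W is 0.810, so M is 55.3%, and that neighbour flask holds 56.0% self-condensation product at 4.00 h.

Readings and results are simulated from invented constants; scatter was added.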